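**Retrosynthetic overview**

1. The target comes from acetylation of the C4' alcohol of a 2,7-dioxabicyclo[3.2.1]octan-3-one. This bicycle closes last (tetrahydrofuran C6'–O7'–C1', then δ-lactone C3'–O2'–C1') from a seco acid–aldehyde made by periodate cleavage of C3'–C1' in a cyclopentanone.
2. The C9–C8' bond is made by decarboxylative addition of the C9 tertiary radical (from an N-acyloxyphthalimide) to a cis-4,5-disubstituted cyclopentenone prepared from (1R,5S)-2-oxabicyclo[3.3.0]oct-6-en-3-one.
3. The seven-membered ring (C1–C6, C10) is closed by olefin metathesis at C3–C4. This bond joins two methylenes next to the gem-dimethyl carbon C5 and is remote from C6, C9 and C10, so all three stereocentres are set on the cyclopentane first. The diene carries an allyl group on the C1 dioxolane carbon and a 1,1-dimethylallyl group on C6.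
4. The cis C6/C10 pair comes from ester-directed hydrogenation of a bicyclic Nazarov enone (temporary ring B: C10–C1–C4–C5–C6), whose C1–C4 bond is then cut by ozonolysis. C9 comes from an auxiliary-controlled methylation of a β-keto ester.
5. Ring order: cyclopentane (bought), temporary cyclopentenone (formed, then cleaved), cycloheptene, tetrahydrofuran acetal and δ-lactone together.

Key step: step 12

Remark (labels): carbocycle C1 (methylidene carbon), C2–C4, C5 (CMe2), C6 and C10 (ring fusion), C7, C8, C9 (quaternary). Oxygen bicycle C1' (acetal CH), O2', C3' (lactone C=O), C4' (CHOAc), C5' (bridgehead CH), C6' (CHCO2Me), O7', C8' (CH bonded to C9).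
Remark (assumption): the L-valine-derived lithio enamine is taken to be methylated on the face that gives the (R)-keto ester 5; if the sense were opposite, the D-amino ester would be used.
Remark (C9 substituent): C9 carries its one-carbon substituent as a methyl ester from the start, because this carboxyl group is the precursor of the C9 radical. The ester lies trans to the two side chains on C6 and C10, and the C9 methyl group lies cis to them.

Step 1
Reactants: 1 methyl 2-oxocyclopentane-1-carboxylate; 2 L-valine tert-butyl ester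
Product: 3 methyl 2-{[(2S)-1-tert-butoxy-3-methyl-1-oxobutan-2-yl]amino}cyclopent-1-ene-1-carboxylate
Conditions: BF3·OEt2 (cat.), benzene, reflux, Dean–Stark
Reagents that add atoms: none
Why: Acid-catalysed enamine formation gives the conjugated, hydrogen-bonded enamino ester, with water removed azeotropically.

Step 2
Reactants: 3 chiral enamino ester
Product: 5 methyl (1R)-1-methyl-2-oxocyclopentane-1-carboxylate, via methylated imine 4 (not isolated)
Conditions: LDA, toluene, HMPA (1 equiv), −78 °C; MeI; then aq. citric acid, 25 °C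
Reagents that add atoms: iodomethane, CI; water, O
Why: Chiral-enamine (aza-enolate) alkylation: the chelated lithio enamine should be methylated on the face selected by the auxiliary, which sets C9, and mild hydrolysis of the imine frees the ketone and the auxiliary.

Step 3
Reactants: 5 (R)-keto ester
Product: 6 methyl (1R)-1-methyl-2-(trifluoromethylsulfonyloxy)cyclopent-2-ene-1-carboxylate
Conditions: KHMDS, THF, −78 °C; PhNTf2, −78 to 0 °C
Reagents that add atoms: N-phenylbis(trifluoromethanesulfonimide), O=S(=O)(N(c1ccccc1)S(=O)(=O)C(F)(F)F)C(F)(F)F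
Why: Enolate triflation: only C6 carries α-hydrogens, so a single enolate forms and O-sulfonylation gives the C10=C6 enol triflate.

Step 4
Reactants: 6 enol triflate; 7 tributyl(2-methylprop-1-en-1-yl)stannane
Product: 8 methyl (1R)-1-methyl-2-(3-methylbut-2-enoyl)cyclopent-2-ene-1-carboxylate
Conditions: Pd(PPh3)4 (5 mol%), LiCl (3 equiv), CO (1 atm), THF, 55 °C
Reagents that add atoms: carbon monoxide, [C-]#[O+]
Why: Carbonylative Stille coupling: oxidative addition of the enol triflate, CO insertion and transmetallation from the alkenylstannane give the cross-conjugated dienone, C1 being the new carbonyl carbon.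

Step 5
Reactants: 8 dienone
Product: 9 methyl (1R)-1,4,4-trimethyl-6-oxo-1,2,3,4,5,6-hexahydropentalene-1-carboxylate (ring B: C10–C1(=O)–C4H2–C5Me2–C6, C6=C10 at the ring fusion)
Conditions: MeSO3H/P2O5 (10:1), 25 °C
Reagents that add atoms: none
Why: Nazarov cyclisation: the protonated dienone closes by 4π-conrotatory electrocyclisation between C6 and C5, and loss of H6, the only β-hydrogen of the oxyallyl cation, gives the ring-fusion enone with C5 as the gem-dimethyl quaternary carbon.

Step 6
Reactants: 9 bicyclic enone
Product: 10 methyl (1R,3aR,6aR)-1,4,4-trimethyl-6-oxooctahydropentalene-1-carboxylate (cis-fused; H6 and H10 on the face of the C9 ester, C9 methyl cis to ring B)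
Conditions: H2 (3 atm), [Ir(cod)(PCy3)(py)]PF6 (5 mol%), CH2Cl2, 25 °C
Reagents that add atoms: none
Why: Carbonyl-directed homogeneous hydrogenation: the cationic iridium catalyst binds the C9 ester and should deliver both hydrogens to that face of the tetrasubstituted alkene, which sets C6 and C10 relative to C9, and the bicyclo[3.3.0] skeleton can only be cis-fused.

Step 7
Reactants: 10 cis-fused ketone
Product: 12 (1R,2R,5R)-2-(methoxycarbonyl)-2-methyl-5-(2-methyl-1-oxopropan-2-yl)cyclopentane-1-carboxylic acid (C1 acid on C10; C4 aldehyde on C5; carboxyl group and C6 chain cis to each other and to the C9 methyl), via trimethylsilyl enol ether 11 (not isolated)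
Conditions: LDA, TMSCl, THF, −78 °C; then O3, CH2Cl2/MeOH, −78 °C; Me2S; aqueous work-up
Reagents that add atoms: ozone, O=[O+][O-]; chlorotrimethylsilane, C[Si](C)(C)Cl (silicon in 11 only)
Why: Kinetic enolisation should go to the C4 methylene and not to the hindered ring-fusion methine C10–H, and ozonolysis of the silyl enol ether cuts C1=C4 to the C1 acid and the C4 aldehyde, leaving C10 untouched.

Step 8
Reactants: 12 acid aldehyde
Product: 13 (1R,2R,5R)-2-(methoxycarbonyl)-2-methyl-5-(2-methylbut-3-en-2-yl)cyclopentane-1-carboxylic acid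
Conditions: Ph3PCH3Br, KHMDS (3.2 equiv), THF, 0 °C; then 12, 0 to 25 °C; aq. citric acid
Reagents that add atoms: methylenetriphenylphosphorane (made in the flask), C=P(c1ccccc1)(c1ccccc1)c1ccccc1
Why: Wittig methylenation of the non-enolisable neopentyl aldehyde; the carboxylate formed first protects C10 from epimerisation.

Step 9
Reactants: 13 vinyl acid
Product: 14 methyl (1R,2R,3R)-2-[methoxy(methyl)carbamoyl]-1-methyl-3-(2-methylbut-3-en-2-yl)cyclopentane-1-carboxylate
Conditions: (COCl)2, DMF (cat.), CH2Cl2, 0 °C; then MeNH(OMe)·HCl, pyridine, 0 to 25 °C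
Reagents that add atoms: N,O-dimethylhydroxylamine hydrochloride, CNOC.Cl
Why: Weinreb amide synthesis through the acid chloride, chosen because the flanked C1 acid needs strong activation; pyridine is too weak a base to form a ketene and scramble C10.

Step 10
Reactants: 14 Weinreb amide
Product: 15 methyl (1R,2R,3R)-2-(but-3-enoyl)-1-methyl-3-(2-methylbut-3-en-2-yl)cyclopentane-1-carboxylate
Conditions: allylMgBr (1.5 equiv), THF, −78 °C; cold aq. NH4Cl
Reagents that add atoms: allylmagnesium bromide, C=CC[Mg]Br
Why: Weinreb ketone synthesis: the Grignard reagent adds once, the magnesium chelate survives until the cold quench, and the β,γ-unsaturated ketone is released only on work-up; the C9 ester on a quaternary carbon should react more slowly.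

Step 11
Reactants: 15 allyl ketone
Product: 16 methyl (1R,2R,3R)-1-methyl-3-(2-methylbut-3-en-2-yl)-2-[2-(prop-2-en-1-yl)-1,3-dioxolan-2-yl]cyclopentane-1-carboxylate
Conditions: TMSOCH2CH2OTMS, TMSOTf (cat.), CH2Cl2, −78 to −20 °C; pyridine quench
Reagents that add atoms: 1,2-bis(trimethylsilyloxy)ethane, C[Si](C)(C)OCCO[Si](C)(C)C
Why: Silyl-transfer ketalisation under aprotic conditions forms the dioxolane without the protic acid that would move the allyl double bond into conjugation or epimerise C10.

Step 12
Reactants: 16 ketal diene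
Product: 17 methyl cis-fused hydroazulene-9-carboxylate with C3=C4 alkene and C1 dioxolane (7-ring: C1, C2, C3=C4, C5Me2, C6, C10)
Conditions: second-generation Grubbs catalyst RuCl2(=CHPh)(PCy3)(H2IMes) (5 mol%), CH2Cl2 (0.002 M), 40 °C, argon purge
Reagents that add atoms: none
Why: The ruthenium benzylidene undergoes [2+2] cycloaddition and cycloreversion first with the unhindered allyl terminus, and the new alkylidene on C3 then adds intramolecularly to the neopentyl vinyl group on C5 and cycloreverts, releasing ethylene and forming C3=C4; the closest known reaction type is ring-closing metathesis of 1,8-dienes to cycloheptenes that carry an allylic quaternary carbon. The ring closes as a seven-membered carbocycle by intramolecular alkene metathesis, the two terminal CH2 groups leaving as ethylene. No stereocentre is created, and C6, C9 and C10 are remote from the reacting carbons. The step needs ring closure to win over cross-metathesis oligomerisation: the cis placement of the two chains on C6 and C10, the gem-dimethyl group on C5 and the fully substituted ketal carbon C1 hold the alkene termini together, and high dilution with removal of ethylene supports this. It also needs the allyl double bond to stay in place and C10 to keep its configuration, which the dioxolane ensures because no enolisable carbonyl group and no 1,1-disubstituted alkene is present.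

Step 13
Reactants: 17 cycloheptene ketal
Product: 18 methyl cis-fused perhydroazulene-9-carboxylate with C1 dioxolane
Conditions: H2 (1 atm), 10% Pd/C, EtOAc, 25 °C
Reagents that add atoms: none
Why: Heterogeneous hydrogenation of the cis-disubstituted C3=C4 alkene; ketal and ester are inert.

Step 14
Reactants: 18 saturated ketal
Product: 19 methyl cis-1,4,4-trimethyl-8-oxodecahydroazulene-1-carboxylate (azulene numbering; C1 ketone in the labels used here)
Conditions: 1 M HCl, THF, 25 °C
Reagents that add atoms: water, O
Why: Ketal hydrolysis of the crowded dioxolane under mild acid, kept short to limit epimerisation at C10.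

Step 15
Reactants: 19 ketone
Product: 20 methyl cis-1,4,4-trimethyl-8-methylidenedecahydroazulene-1-carboxylate
Conditions: Zn dust, CH2Br2, TiCl4, THF (reagent preformed at −40 to 5 °C); then 19, CH2Cl2, 0 to 25 °C; aq. NaHCO3
Reagents that add atoms: dibromomethane, BrCBr
Why: Takai–Lombardo methylenation: the zinc–titanium gem-dimetallic methylene reagent made from CH2Br2, Zn and TiCl4 is Lewis acidic and not basic, so the enolisable ring-fusion centre C10 should not epimerise, and it converts ketones but leaves the hindered ester alone.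

Step 16
Reactants: 20 methylidene ester
Product: 21 cis-1,4,4-trimethyl-8-methylidenedecahydroazulene-1-carboxylic acid
Conditions: n-PrSLi, HMPA, 25 °C; then 1 M HCl
Reagents that add atoms: none
Why: SN2 demethylation of the hindered methyl ester by thiolate attacks the O-methyl carbon and avoids the blocked carbonyl carbon.

Step 17
Reactants: 21 hydroazulene acid
Product: 22 1,3-dioxoisoindolin-2-yl ester of acid 21
Conditions: N-hydroxyphthalimide, DIC, DMAP (cat.), CH2Cl2, 25 °C
Reagents that add atoms: N-hydroxyphthalimide, O=C1c2ccccc2C(=O)N1O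
Why: Carbodiimide esterification gives the redox-active N-acyloxyphthalimide.

Step 18
Reactants: 23 (1R,5S)-2-oxabicyclo[3.3.0]oct-6-en-3-one
Product: 24 (1R,5R)-4-exo-hydroxy-2-oxabicyclo[3.3.0]oct-6-en-3-one (OH trans to the cyclopentene carbon on the lactone ring)
Conditions: KHMDS, THF, −78 °C; 2-(phenylsulfonyl)-3-phenyloxaziridine; AcOH quench
Reagents that add atoms: 2-(phenylsulfonyl)-3-phenyloxaziridine, O=S(=O)(N1OC1c1ccccc1)c1ccccc1
Why: Enolate hydroxylation with an N-sulfonyloxaziridine: the oxidant should attack the convex face of the cis-fused lactone enolate, which sets C6' with the configuration of the target.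

Step 19
Reactants: 24 hydroxy lactone
Product: 25 4-exo-(triethylsilyloxy) lactone
Conditions: TESCl, imidazole, DMF, 0 °C
Reagents that add atoms: chlorotriethylsilane, CC[Si](Cl)(CC)CC
Why: Silylation of the secondary alcohol.

Step 20
Reactants: 25 silyloxy lactone
Product: 27 methyl 2-[(1S,5R)-5-hydroxycyclopent-2-en-1-yl]-2-(triethylsilyloxy)acetate (ring OH cis to the side chain; C6' as in 24), via lithium carboxylate 26 (not isolated)
Conditions: LiOH·H2O (1.05 equiv), THF/H2O, 0 °C; evaporate; MeI, DMF, 0 to 25 °C
Reagents that add atoms: lithium hydroxide, [Li+].[OH-]; iodomethane, CI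
Why: Lactone saponification followed by O-alkylation of the carboxylate; keeping the medium neutral after saponification avoids relactonisation.

Step 21
Reactants: 27 hydroxy ester
Product: 28 methyl 2-[(1S,5R)-5-(tert-butyldimethylsilyloxy)cyclopent-2-en-1-yl]-2-(triethylsilyloxy)acetate
Conditions: TBSOTf, 2,6-lutidine, CH2Cl2, −78 °C
Reagents that add atoms: tert-butyldimethylsilyl trifluoromethanesulfonate, CC(C)(C)[Si](C)(C)OS(=O)(=O)C(F)(F)F
Why: Silylation with the silyl triflate caps the hindered C4' alcohol before it can relactonise.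

Step 22
Reactants: 28 bis-silyl cyclopentene
Product: 29 methyl 2-[cis-5-(tert-butyldimethylsilyloxy)-4-oxocyclopent-2-en-1-yl]-2-(triethylsilyloxy)acetate (enone C3'(=O)–C1'=C8'; C4'–OTBS cis to the C5' side chain)
Conditions: Rh2(cap)4 [dirhodium tetrakis(caprolactamate), Rh2(C6H10NO)4] (1 mol%), t-BuOOH (5 equiv), K2CO3, CH2Cl2, 25 °C
Reagents that add atoms: tert-butyl hydroperoxide, CC(C)(C)OO
Why: Allylic C–H oxidation by tert-butylperoxyl radicals converts the allylic methylene C3' into the enone carbonyl; the methylene hydrogens are more accessible than the tertiary C5'–H.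

Step 23
Reactants: 22 N-acyloxyphthalimide; 29 cyclopentenone
Product: 30 conjugate adduct: cyclopentanone with C9 of the hydroazulene bonded to C8', trans to the C5' side chain
Conditions: Ru(bpy)3(PF6)2 (1 mol%), Hantzsch ester (1.5 equiv), i-Pr2NEt, CH2Cl2, blue LEDs, 25 °C
Reagents that add atoms: none
Why: Giese addition under photoredox conditions: single-electron reduction of the phthalimide ester and loss of CO2 give the C9 tertiary radical, which should add to C8' on the face opposite the C5' side chain and the C4' silyl ether while itself being attacked on the convex face of the cis-hydroazulene (anti to the C10–C1 bond), which sets C9 and C8'; hydrogen-atom transfer from the dihydropyridine ends the sequence.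

Step 24
Reactants: 30 adduct ketone
Product: 31 α-hydroxy ketone (C1'–OH, drawn trans to the C8' substituent)
Conditions: KHMDS, THF, −78 °C; 2-(phenylsulfonyl)-3-phenyloxaziridine; AcOH quench
Reagents that add atoms: 2-(phenylsulfonyl)-3-phenyloxaziridine, O=S(=O)(N1OC1c1ccccc1)c1ccccc1
Why: Enolate hydroxylation: kinetic enolisation should occur at the C1' methylene, away from the silyloxy-bearing C4', and the oxaziridine adds anti to the C8' substituent; the configuration at C1' is lost later.

Step 25
Reactants: 31 α-hydroxy ketone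
Product: 32 diol (C6'–OH and C1'–OH free, C4'–OTBS kept)
Conditions: PPTS (cat.), MeOH, 0 to 25 °C
Reagents that add atoms: none
Why: Acid-catalysed methanolysis removes the triethylsilyl ether selectively, as it is far more acid-labile than the tert-butyldimethylsilyl ether.

Step 26
Reactants: 32 diol ketone
Product: 34 4'-O-TBS-protected 2,7-dioxabicyclo[3.2.1]octan-3-one (target skeleton), via seco acid aldehyde 33 (not isolated)
Conditions: NaIO4, THF/H2O (pH 7), 25 °C; then PPTS (cat.), benzene, 4 Å sieves, 40 °C
Reagents that add atoms: sodium periodate, [Na+].[O-]I(=O)(=O)=O (carboxyl oxygen of 33)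
Why: Periodate cleavage of the α-hydroxy ketone cuts C3'–C1' to the C3' acid and the C1' aldehyde; the C6' hydroxyl closes the five-membered lactol on C1', and acid-catalysed acylal formation with the C3' acid closes the δ-lactone, the bridged ring fixing the configuration at C1'.

Step 27
Reactants: 34 silyl-protected bicycle
Product: 35 C4' alcohol
Conditions: HF·pyridine, THF, 0 to 25 °C
Reagents that add atoms: none
Why: Fluoride desilylation; the acylal and the exocyclic alkene should tolerate the buffered acid.

Step 28
Reactants: 35 C4' alcohol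
Product: 36 target
Conditions: Ac2O, DMAP (cat.), pyridine, CH2Cl2, 0 °C
Reagents that add atoms: acetic anhydride, CC(=O)OC(C)=O
Why: DMAP-catalysed acetylation of the only free hydroxyl group.

**Compound list**

1 | methyl 2-oxocyclopentane-1-carboxylate | COC(=O)C1CCCC1=O | starting material
2 | L-valine tert-butyl ester | CC(C)[C@H](N)C(=O)OC(C)(C)C | starting material
3 | methyl 2-{[(2S)-1-tert-butoxy-3-methyl-1-oxobutan-2-yl]amino}cyclopent-1-ene-1-carboxylate | COC(=O)C1=C(N[C@@H](C(C)C)C(=O)OC(C)(C)C)CCC1 | intermediate
4 | methyl (1R)-2-{[(2S)-1-tert-butoxy-3-methyl-1-oxobutan-2-yl]imino}-1-methylcyclopentane-1-carboxylate | COC(=O)[C@]1(C)CCCC1=N[C@@H](C(C)C)C(=O)OC(C)(C)C | intermediate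
5 | methyl (1R)-1-methyl-2-oxocyclopentane-1-carboxylate | COC(=O)[C@]1(C)CCCC1=O | intermediate
6 | methyl (1R)-1-methyl-2-(trifluoromethylsulfonyloxy)cyclopent-2-ene-1-carboxylate | COC(=O)[C@]1(C)CCC=C1OS(=O)(=O)C(F)(F)F | intermediate
7 | tributyl(2-methylprop-1-en-1-yl)stannane | CC(C)=C[Sn](CCCC)(CCCC)CCCC | starting material
8 | methyl (1R)-1-methyl-2-(3-methylbut-2-enoyl)cyclopent-2-ene-1-carboxylate | COC(=O)[C@]1(C)CCC=C1C(=O)C=C(C)C | intermediate
9 | methyl (1R)-1,4,4-trimethyl-6-oxo-1,2,3,4,5,6-hexahydropentalene-1-carboxylate | COC(=O)[C@]1(C)CCC2=C1C(=O)CC2(C)C | intermediate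
10 | methyl (1R,3aR,6aR)-1,4,4-trimethyl-6-oxooctahydropentalene-1-carboxylate (cis-fused) | COC(=O)[C@]1(C)CC[C@@H]2[C@H]1C(=O)CC2(C)C | intermediate
11 | trimethylsilyl enol ether of 10 (C1(OTMS)=C4) | COC(=O)[C@]1(C)CC[C@@H]2[C@H]1C(O[Si](C)(C)C)=CC2(C)C | intermediate
12 | (1R,2R,5R)-2-(methoxycarbonyl)-2-methyl-5-(2-methyl-1-oxopropan-2-yl)cyclopentane-1-carboxylic acid (carboxyl, C9 methyl and C6 chain on one face) | COC(=O)[C@]1(C)CC[C@@H](C(C)(C)C=O)[C@H]1C(=O)O | intermediate
13 | (1R,2R,5R)-2-(methoxycarbonyl)-2-methyl-5-(2-methylbut-3-en-2-yl)cyclopentane-1-carboxylic acid | COC(=O)[C@]1(C)CC[C@@H](C(C)(C)C=C)[C@H]1C(=O)O | intermediate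
14 | methyl (1R,2R,3R)-2-[methoxy(methyl)carbamoyl]-1-methyl-3-(2-methylbut-3-en-2-yl)cyclopentane-1-carboxylate | COC(=O)[C@]1(C)CC[C@@H](C(C)(C)C=C)[C@H]1C(=O)N(C)OC | intermediate
15 | methyl (1R,2R,3R)-2-(but-3-enoyl)-1-methyl-3-(2-methylbut-3-en-2-yl)cyclopentane-1-carboxylate | COC(=O)[C@]1(C)CC[C@@H](C(C)(C)C=C)[C@H]1C(=O)CC=C | intermediate
16 | methyl (1R,2R,3R)-1-methyl-3-(2-methylbut-3-en-2-yl)-2-[2-(prop-2-en-1-yl)-1,3-dioxolan-2-yl]cyclopentane-1-carboxylate (metathesis precursor) | COC(=O)[C@]1(C)CC[C@@H](C(C)(C)C=C)[C@H]1C2(CC=C)OCCO2 | intermediate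
17 | methyl cis-hydroazulene-9-carboxylate with C3=C4 alkene and C1 dioxolane (metathesis product) | COC(=O)[C@]1(C)CC[C@@H]2[C@H]1C3(CC=CC2(C)C)OCCO3 | intermediate
18 | methyl cis-perhydroazulene-9-carboxylate with C1 dioxolane | COC(=O)[C@]1(C)CC[C@@H]2[C@H]1C3(CCCC2(C)C)OCCO3 | intermediate
19 | methyl cis-1,4,4-trimethyl-8-oxodecahydroazulene-1-carboxylate | COC(=O)[C@]1(C)CC[C@@H]2[C@H]1C(=O)CCCC2(C)C | intermediate
20 | methyl cis-1,4,4-trimethyl-8-methylidenedecahydroazulene-1-carboxylate | COC(=O)[C@]1(C)CC[C@@H]2[C@H]1C(=C)CCCC2(C)C | intermediate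
21 | cis-1,4,4-trimethyl-8-methylidenedecahydroazulene-1-carboxylic acid | OC(=O)[C@]1(C)CC[C@@H]2[C@H]1C(=C)CCCC2(C)C | intermediate
22 | 1,3-dioxoisoindolin-2-yl ester of 21 | O=C(ON1C(=O)c2ccccc2C1=O)[C@]3(C)CC[C@@H]4[C@H]3C(=C)CCCC4(C)C | intermediate
23 | (1R,5S)-2-oxabicyclo[3.3.0]oct-6-en-3-one | O=C1C[C@H]2C=CC[C@H]2O1 | starting material
24 | (1R,5R)-4-exo-hydroxy-2-oxabicyclo[3.3.0]oct-6-en-3-one | O=C1[C@H](O)[C@H]2C=CC[C@H]2O1 | intermediate
25 | (1R,5S)-4-exo-(triethylsilyloxy)-2-oxabicyclo[3.3.0]oct-6-en-3-one | O=C1[C@H](O[Si](CC)(CC)CC)[C@H]2C=CC[C@H]2O1 | intermediate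
26 | lithium 2-[(1S,5R)-5-hydroxycyclopent-2-en-1-yl]-2-(triethylsilyloxy)acetate | [Li+].[O-]C(=O)[C@H](O[Si](CC)(CC)CC)[C@H]1C=CC[C@H]1O | intermediate
27 | methyl 2-[(1S,5R)-5-hydroxycyclopent-2-en-1-yl]-2-(triethylsilyloxy)acetate | COC(=O)[C@H](O[Si](CC)(CC)CC)[C@H]1C=CC[C@H]1O | intermediate
28 | methyl 2-[(1S,5R)-5-(tert-butyldimethylsilyloxy)cyclopent-2-en-1-yl]-2-(triethylsilyloxy)acetate | COC(=O)[C@H](O[Si](CC)(CC)CC)[C@H]1C=CC[C@H]1O[Si](C)(C)C(C)(C)C | intermediate
29 | methyl 2-[cis-5-(tert-butyldimethylsilyloxy)-4-oxocyclopent-2-en-1-yl]-2-(triethylsilyloxy)acetate | COC(=O)[C@H](O[Si](CC)(CC)CC)[C@H]1C=CC(=O)[C@H]1O[Si](C)(C)C(C)(C)C | intermediate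
30 | radical adduct: cyclopentanone with hydroazulenyl C9 on C8' (trans to the C5' side chain) | COC(=O)[C@H](O[Si](CC)(CC)CC)[C@H]1[C@H]([C@]2(C)CC[C@@H]3[C@H]2C(=C)CCCC3(C)C)CC(=O)[C@H]1O[Si](C)(C)C(C)(C)C | intermediate
31 | C1'-hydroxy ketone from 30 | COC(=O)[C@H](O[Si](CC)(CC)CC)[C@H]1[C@H]([C@]2(C)CC[C@@H]3[C@H]2C(=C)CCCC3(C)C)[C@@H](O)C(=O)[C@H]1O[Si](C)(C)C(C)(C)C | intermediate
32 | C6',C1'-diol ketone (C4'–OTBS) | COC(=O)[C@H](O)[C@H]1[C@H]([C@]2(C)CC[C@@H]3[C@H]2C(=C)CCCC3(C)C)[C@@H](O)C(=O)[C@H]1O[Si](C)(C)C(C)(C)C | intermediate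
33 | seco acid aldehyde (C3' acid, C1' aldehyde, C6' alcohol, C4'–OTBS) | COC(=O)[C@H](O)[C@@H]([C@H]([C@]1(C)CC[C@@H]2[C@H]1C(=C)CCCC2(C)C)C=O)[C@H](O[Si](C)(C)C(C)(C)C)C(=O)O | intermediate
34 | 4'-O-(tert-butyldimethylsilyl) analogue of the target alcohol | C=C1CCCC(C)(C)[C@@H]2CC[C@@](C)([C@@H]3[C@@H]4OC(=O)[C@@H](O[Si](C)(C)C(C)(C)C)[C@H]3[C@H](C(=O)OC)O4)[C@H]12 | intermediate
35 | C4' alcohol (desacetyl target) | C=C1CCCC(C)(C)[C@@H]2CC[C@@](C)([C@@H]3[C@@H]4OC(=O)[C@@H](O)[C@H]3[C@H](C(=O)OC)O4)[C@H]12 | intermediate
36 | CNP0215240.1 | C=C1CCCC(C)(C)[C@@H]2CC[C@@](C)([C@@H]3[C@@H]4OC(=O)[C@@H](OC(C)=O)[C@H]3[C@H](C(=O)OC)O4)[C@H]12 | target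

**Step count and risks**

Total step count: 28. Longest linear sequence: 23 steps (steps 1–17, then 23–28); steps 18–22 prepare the enone 29 in a side branch.

Steps most likely to fail:

Step 11. The dioxolane must form at a carbonyl carbon flanked by the C9 methyl and the C5 dimethylallyl group on the same face, so ketal formation may be slower than migration of the allyl double bond into conjugation or epimerisation at C10. The fallback carries C1 as a carbinol through the ring closure. It sets out from ketone 15: reduction with NaBH4/CeCl3·7H2O in MeOH at −78 °C should give the homoallylic alcohol F1 (either C1 epimer, the hindered ester untouched). Ring-closing metathesis of F1 with the same ruthenium catalyst should give the cycloheptenol F2, hydrogenation over Pd/C the saturated alcohol F3, and Dess–Martin oxidation (NaHCO3 buffer) returns to the route at ketone 19, with no acidic deketalisation.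

Step 23. The hindered tertiary radical may be reduced or disproportionate faster than it adds to a β-carbon that sits next to the substituted C5'. The fallback adds an activating group to the acceptor. It sets out from enone 29: chlorine addition and dehydrochlorination (PhICl2, pyridine) should give the 2-chloro enone F4, a better radical acceptor whose adduct radical is also more easily reduced. Coupling of 22 with F4 under the same photoredox conditions should give the α-chloro ketone F5 (C1' epimers), and reductive dechlorination with Bu3SnH and AIBN returns to the route at ketone 30.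

Step 22. Hydrogen abstraction may compete at the tertiary allylic C5'–H, and oxygen may be delivered with allylic transposition, giving regioisomeric enones or over-oxidation. The fallback replaces the radical oxidation by an ene and sigmatropic sequence. It sets out from cyclopentene 28: SeO2 (cat.) with t-BuOOH should hydroxylate the methylene carbon C3' without moving the double bond (ene reaction then [2,3]-shift) to give the allylic alcohol F6 (C3' epimers), and MnO2 oxidation returns to the route at enone 29.

Further compounds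
F1 | step 11 | methyl (1R,2R,3R)-2-(1-hydroxybut-3-en-1-yl)-1-methyl-3-(2-methylbut-3-en-2-yl)cyclopentane-1-carboxylate (C1 epimers) | COC(=O)[C@]1(C)CC[C@@H](C(C)(C)C=C)[C@H]1C(O)CC=C
F2 | step 11 | methyl cis-hydroazulene-9-carboxylate with C3=C4 alkene and C1 hydroxyl (C1 epimers) | COC(=O)[C@]1(C)CC[C@@H]2[C@H]1C(O)CC=CC2(C)C
F3 | step 11 | methyl cis-perhydroazulene-9-carboxylate with C1 hydroxyl (C1 epimers) | COC(=O)[C@]1(C)CC[C@@H]2[C@H]1C(O)CCCC2(C)C
F4 | step 23 | methyl 2-[cis-5-(tert-butyldimethylsilyloxy)-3-chloro-4-oxocyclopent-2-en-1-yl]-2-(triethylsilyloxy)acetate | COC(=O)[C@H](O[Si](CC)(CC)CC)[C@H]1C=C(Cl)C(=O)[C@H]1O[Si](C)(C)C(C)(C)C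
F5 | step 23 | C1'-chloro analogue of adduct 30 (C1' epimers) | COC(=O)[C@H](O[Si](CC)(CC)CC)[C@H]1[C@H]([C@]2(C)CC[C@@H]3[C@H]2C(=C)CCCC3(C)C)C(Cl)C(=O)[C@H]1O[Si](C)(C)C(C)(C)C
F6 | step 22 | methyl 2-[5-(tert-butyldimethylsilyloxy)-4-hydroxycyclopent-2-en-1-yl]-2-(triethylsilyloxy)acetate (C3' epimers) | COC(=O)[C@H](O[Si](CC)(CC)CC)[C@H]1C=CC(O)[C@H]1O[Si](C)(C)C(C)(C)C
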